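**Strategy.** The 1,2-dioxolane (O1, O2, C3 bearing the acetic acid arm, C4, C5 bearing the side chain) is disconnected across C4–C5 and O2–C3 into a three-atom C5–O1–O2 unit and a two-carbon C4=C3 unit. The key step is a Lewis-acid-mediated (3+2) annulation. A silylperoxycarbenium ion centred on C5, already carrying the complete (R)-methyl-branched phenyldienyl side chain, is attacked by the terminal CH2 of methyl 3-methylbut-3-enoate, and the tertiary cation at C3 is captured by the distal peroxide oxygen. It exploits that C5 is a ketone-level carbon bound to O–O and that C3 is a fully substituted, cation-stabilising carbon. The precursor is the triethylsilyl methyl peroxyketal of an enantioenriched open-chain methyl ketone.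

Key step: step 8

Remark (assumption): in step 5 the Josiphos antipode is taken to be the one that delivers the alkyl group to the Si face of C4 of enone 8. Which commercial antipode this is would be fixed by a trial run, and the mirror-image ligand would be used if the sense proved opposite.

Step 1
Reactants: 1 ethyl 5-bromopentanoate
Product: 3 7-bromohept-1-en-3-ol (racemic), via 5-bromopentanal 2 (not isolated)
Conditions: i-Bu2AlH (1.05 equiv), CH2Cl2, −78 °C; then CH2=CHMgBr (THF), −78 → 0 °C; aq. potassium sodium tartrate
Reagents that add atoms: vinylmagnesium bromide, C=C[Mg]Br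
Why: Half-reduction of the ester gives an aluminium hemiacetal that is stable at −78 °C and releases aldehyde 2 only as the Grignard reagent is added, so 1,2-addition (Grignard addition) should give the allylic alcohol, whose uncontrolled carbinol stereocentre is destroyed in step 2.

Step 2
Reactants: 3 7-bromohept-1-en-3-ol
Product: 4 ethyl (E)-9-bromonon-4-enoate
Conditions: CH3C(OEt)3 (5 equiv), EtCO2H (cat.), 140 °C, distillation of EtOH
Reagents that add atoms: triethyl orthoacetate, CC(OCC)(OCC)OCC
Why: Johnson–Claisen rearrangement of the mixed ketene acetal through a chair transition state with the bromobutyl group equatorial should give the (E)-γ,δ-unsaturated ester.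

Step 3
Reactants: 4 ethyl (E)-9-bromonon-4-enoate
Product: 5 (E)-9-bromonon-4-enal
Conditions: i-Bu2AlH (1.05 equiv), CH2Cl2, −78 °C; aq. potassium sodium tartrate
Reagents that add atoms: none
Why: Low-temperature DIBAL half-reduction of an ester stops at the aldehyde because the tetrahedral aluminium hemiacetal survives until work-up, and the alkyl bromide and alkene are inert.

Step 4
Reactants: 5 (E)-9-bromonon-4-enal, 6 diethyl benzylphosphonate
Product: 7 [(1E,5E)-10-bromodeca-1,5-dien-1-yl]benzene
Conditions: 6, KOt-Bu (1.05 equiv), THF, 0 °C; then 5, 0 °C → rt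
Reagents that add atoms: none
Why: Horner–Wadsworth–Emmons olefination with the pre-formed benzylphosphonate anion should give the (E)-styrene through the thermodynamically preferred anti adduct, and the aldehyde is consumed faster than the primary bromide is attacked.

Step 5
Reactants: 7 [(1E,5E)-10-bromodeca-1,5-dien-1-yl]benzene, 8 (E)-pent-3-en-2-one
Product: 10 (4R,9E,13E)-4-methyl-14-phenyltetradeca-9,13-dien-2-one, via Grignard reagent 9 (not isolated)
Conditions: Mg, Et2O, rt; then slow addition to 8 (1.3 equiv, distilled), CuBr·SMe2 (5 mol %), 1-[2-(diphenylphosphino)ferrocenyl]ethyldicyclohexylphosphine (Josiphos, 6 mol %, Si-face-directing antipode), t-BuOMe, −75 °C; aq. NH4Cl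
Reagents that add atoms: none
Why: Copper-catalysed asymmetric conjugate addition of a Grignard reagent to an acyclic enone, in which the chiral ferrocenyl diphosphine–copper complex delivers the alkyl group to the Si face of C4 (ligand control), should set the (R) methyl-bearing stereocentre.

Step 6
Reactants: 10 (4R,9E,13E)-4-methyl-14-phenyltetradeca-9,13-dien-2-one
Product: 11 (4R,9E,13E)-2,2-dimethoxy-4-methyl-14-phenyltetradeca-9,13-diene
Conditions: HC(OMe)3 (3 equiv), MeOH, PPTS (cat.), rt; Et3N quench
Reagents that add atoms: trimethyl orthoformate, COC(OC)OC; methanol, CO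
Why: Acid-catalysed ketalisation of an unhindered methyl ketone is driven to completion by the orthoformate as water scavenger and leaves the alkenes and the stereocentre untouched.

Step 7
Reactants: 11 (4R,9E,13E)-2,2-dimethoxy-4-methyl-14-phenyltetradeca-9,13-diene
Product: 13 triethyl{[(4R,9E,13E)-2-methoxy-4-methyl-14-phenyltetradeca-9,13-dien-2-yl]peroxy}silane (both C2 epimers), via methoxy hydroperoxide 12 (not isolated)
Conditions: H2O2 (anhydrous, ca. 3 M in Et2O, 4 equiv), camphorsulfonic acid (5 mol %), Et2O, 0 °C; NaHCO3 wash; then Et3SiCl, imidazole, DMF, 0 °C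
Reagents that add atoms: hydrogen peroxide, OO; chlorotriethylsilane, CC[Si](Cl)(CC)CC
Why: Acid-catalysed perhydrolysis of the ketal (exchange of one methoxy group for OOH through the oxocarbenium ion) followed by O-silylation of the hydroperoxide should give the silyl peroxyketal, whose new C2 stereocentre is formed without control but is erased on ionisation in step 8.

Step 8
Reactants: 13 triethyl{[(4R,9E,13E)-2-methoxy-4-methyl-14-phenyltetradeca-9,13-dien-2-yl]peroxy}silane, 14 methyl 3-methylbut-3-enoate
Product: 17 methyl 2-[(3R,5R)-3,5-dimethyl-5-[(2R,7E,11E)-2-methyl-12-phenyldodeca-7,11-dien-1-yl]-1,2-dioxolan-3-yl]acetate, via silylperoxycarbenium ion 15 (not isolated), via tertiary carbocation 16 (not isolated)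
Conditions: SnCl4 (1.5 equiv), 14 (5 equiv), CH2Cl2, −78 °C, slow addition of 13; aq. NaHCO3; chromatographic separation of diastereomers
Reagents that add atoms: none
Why: SnCl4 ionises the methoxy group of 13 to give silylperoxycarbenium ion 15, whose C5 is attacked by the unhindered terminal CH2 of 14 (Markovnikov, C4–C5 bond) to give tertiary carbocation 16, which is captured by the silylated distal peroxide oxygen (O2–C3 bond) with loss of the triethylsilyl group. The closest known reaction type is the Lewis-acid-mediated annulation of triethylsilyl peroxyketals with 1,1-disubstituted alkenes to give 1,2-dioxolanes. The dioxolane is closed in a stepwise polar (3+2) mode, the second event being a five-membered cation capture through an envelope transition state. C5 is set in the first event by face selection on planar 15 under only weak 1,3-induction from the methyl-bearing side-chain centre, and C3 is set in the ring closure relative to C5, the envelope with both CH2 arms pseudo-equatorial leading to the required cis (3R,5R) arrangement. The step needs chemoselectivity for the alkene of 14 over the 1,2-disubstituted and styrenyl alkenes of the side chain, which the excess of 14, the slow addition of 13 and the accessible, cation-stabilising 1,1-disubstituted terminus should secure. Because the substrate cannot secure high diastereoselectivity, the (3R,5R) isomer is to be separated from its diastereomers by chromatography at the stage of ester 17.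

Step 9
Reactants: 17 methyl 2-[(3R,5R)-3,5-dimethyl-5-[(2R,7E,11E)-2-methyl-12-phenyldodeca-7,11-dien-1-yl]-1,2-dioxolan-3-yl]acetate
Product: 18 2-[(3R,5R)-3,5-dimethyl-5-[(2R,7E,11E)-2-methyl-12-phenyldodeca-7,11-dien-1-yl]-1,2-dioxolan-3-yl]acetic acid
Conditions: LiOH·H2O (3 equiv), THF/H2O, 0 °C → rt; then 1 M HCl to pH 3
Reagents that add atoms: lithium hydroxide, [Li+].[OH-]
Why: Saponification (acyl–oxygen cleavage) of the methyl ester should leave the peroxide intact, because C3 and C5 carry no hydrogen for base-induced peroxide fragmentation and the quaternary stereocentres cannot epimerise.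

**Compound list**

1 | ethyl 5-bromopentanoate | CCOC(=O)CCCCBr | starting material
2 | 5-bromopentanal | O=CCCCCBr | intermediate
3 | 7-bromohept-1-en-3-ol (racemic) | C=CC(O)CCCCBr | intermediate
4 | ethyl (E)-9-bromonon-4-enoate | CCOC(=O)CC/C=C/CCCCBr | intermediate
5 | (E)-9-bromonon-4-enal | O=CCC/C=C/CCCCBr | intermediate
6 | diethyl benzylphosphonate | CCOP(=O)(Cc1ccccc1)OCC | starting material
7 | [(1E,5E)-10-bromodeca-1,5-dien-1-yl]benzene | BrCCCC/C=C/CC/C=C/c1ccccc1 | intermediate
8 | (E)-pent-3-en-2-one | C/C=C/C(C)=O | starting material
9 | [(5E,9E)-10-phenyldeca-5,9-dien-1-yl]magnesium bromide | Br[Mg]CCCC/C=C/CC/C=C/c1ccccc1 | intermediate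
10 | (4R,9E,13E)-4-methyl-14-phenyltetradeca-9,13-dien-2-one | C[C@H](CCCC/C=C/CC/C=C/c1ccccc1)CC(C)=O | intermediate
11 | (4R,9E,13E)-2,2-dimethoxy-4-methyl-14-phenyltetradeca-9,13-diene | C[C@H](CCCC/C=C/CC/C=C/c1ccccc1)CC(C)(OC)OC | intermediate
12 | (4R,9E,13E)-2-hydroperoxy-2-methoxy-4-methyl-14-phenyltetradeca-9,13-diene (both C2 epimers) | C[C@H](CCCC/C=C/CC/C=C/c1ccccc1)CC(C)(OC)OO | intermediate
13 | triethyl{[(4R,9E,13E)-2-methoxy-4-methyl-14-phenyltetradeca-9,13-dien-2-yl]peroxy}silane (both C2 epimers) | C[C@H](CCCC/C=C/CC/C=C/c1ccccc1)CC(C)(OC)OO[Si](CC)(CC)CC | intermediate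
14 | methyl 3-methylbut-3-enoate | C=C(C)CC(=O)OC | starting material
15 | silylperoxycarbenium ion, [(4R,9E,13E)-4-methyl-14-phenyltetradeca-9,13-dien-2-ylidene](triethylsilyloxy)oxonium | C[C@H](CCCC/C=C/CC/C=C/c1ccccc1)CC(C)=[O+]O[Si](CC)(CC)CC | intermediate
16 | tertiary carbocation formed by C4–C5 bond formation (triethylsilylperoxy group on C5, cation on the carbon that becomes C3) | C[C@H](CCCC/C=C/CC/C=C/c1ccccc1)C[C@](C)(C[C+](C)CC(=O)OC)OO[Si](CC)(CC)CC | intermediate
17 | methyl 2-[(3R,5R)-3,5-dimethyl-5-[(2R,7E,11E)-2-methyl-12-phenyldodeca-7,11-dien-1-yl]-1,2-dioxolan-3-yl]acetate | C[C@H](CCCC/C=C/CC/C=C/c1ccccc1)C[C@]1(C)C[C@](C)(CC(=O)OC)OO1 | intermediate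
18 | 2-[(3R,5R)-3,5-dimethyl-5-[(2R,7E,11E)-2-methyl-12-phenyldodeca-7,11-dien-1-yl]-1,2-dioxolan-3-yl]acetic acid | C[C@H](CCCC/C=C/CC/C=C/c1ccccc1)C[C@]1(C)C[C@](C)(CC(=O)O)OO1 | target

**Total step count:** 9. **Longest linear sequence:** 9 steps (from 1; compounds 6, 8 and 14 are purchased).

**Steps most likely to fail**

1. Step 8 (key step). The ester group makes 14 a weakened π-nucleophile, through its inductive effect and through complexation with SnCl4. Capture of ion 15 may therefore be outrun by Hock/Criegee-type fragmentation of the peroxycarbenium ion or by attack of the styrenyl alkene of a second molecule. In addition, face selection at C5 and C3 is only weakly biased, so the wanted isomer may be a minor part of a mixture that is hard to separate. The fallback makes the same two bonds stepwise with known reactions, setting out from 13 and coming back at 17. Methyl 3-methylbut-2-enoate would be converted with LiN(i-Pr)2 and Me3SiCl into the silyl dienolate [(1-methoxy-3-methylbuta-1,3-dien-1-yl)oxy]trimethylsilane F1. Its far more nucleophilic γ-carbon should add to the peroxycarbenium ion generated from 13 with Me3SiOTf in CH2Cl2 at −78 °C (vinylogous Mukaiyama-type addition, C4–C5 bond). This should give the silylperoxy enoate methyl (2E,7R,12E,16E)-3,5,7-trimethyl-17-phenyl-5-[(triethylsilyl)peroxy]heptadeca-2,12,16-trienoate F2. Bu4NF in THF would then remove the triethylsilyl group, and the liberated peroxide anion should close onto the enoate in a 5-exo-trig oxa-Michael addition (O2–C3 bond) to give 17. In this variant the C3 epimers can be re-equilibrated by base through retro-Michael/Michael addition, so the unwanted C3 epimer can be recycled.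

2. Step 7. The ketal/H2O2 exchange is an equilibrium that may stall, run on to the geminal dihydroperoxide, or fall back to ketone 10 through adventitious hydrolysis. The fallback replaces exchange by an irreversible addition, setting out from 11 and coming back at 13. Me3SiOTf and i-Pr2NEt in CH2Cl2 at 0 °C should eliminate methanol from 11 to give the enol ether (4R,9E,13E)-2-methoxy-4-methyl-14-phenyltetradeca-1,9,13-triene F3 (a double-bond regioisomer would behave identically). Acid-catalysed Markovnikov addition of ethereal H2O2 across the enol ether should give hydroperoxide 12, which is silylated as in step 7 to 13.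

3. Step 5. Radical cyclisation during magnesium insertion, competing 1,2-addition and incomplete enantioface discrimination for this pairing of a long-chain Grignard reagent with a small enone may erode the yield and the enantiomeric purity of 10. The fallback uses auxiliary control, setting out from 7 and coming back at 10. (R)-4-Phenyloxazolidin-2-one would be N-acylated (n-BuLi, (E)-but-2-enoyl chloride) to (R)-3-[(E)-but-2-enoyl]-4-phenyloxazolidin-2-one F4. Grignard reagent 9 from 7 with CuBr·SMe2 in THF at −40 °C should add to the magnesium-chelated s-cis imide anti to the phenyl group. This should give (R)-3-[(3R,8E,12E)-3-methyl-13-phenyltrideca-8,12-dienoyl]-4-phenyloxazolidin-2-one F5, a diastereomer that can be purified. Me(MeO)NH·HCl with AlMe3 should convert it into the Weinreb amide (3R,8E,12E)-N-methoxy-N,3-dimethyl-13-phenyltrideca-8,12-dienamide F6, and MeMgBr then gives ketone 10.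

**Further compounds**

F1 | step 8 | [(1-methoxy-3-methylbuta-1,3-dien-1-yl)oxy]trimethylsilane | COC(O[Si](C)(C)C)=CC(C)=C
F2 | step 8 | methyl (2E,7R,12E,16E)-3,5,7-trimethyl-17-phenyl-5-[(triethylsilyl)peroxy]heptadeca-2,12,16-trienoate (both C5 epimers) | C[C@H](CCCC/C=C/CC/C=C/c1ccccc1)CC(C)(C/C(C)=C/C(=O)OC)OO[Si](CC)(CC)CC
F3 | step 7 | (4R,9E,13E)-2-methoxy-4-methyl-14-phenyltetradeca-1,9,13-triene | C[C@H](CCCC/C=C/CC/C=C/c1ccccc1)CC(=C)OC
F4 | step 5 | (R)-3-[(E)-but-2-enoyl]-4-phenyloxazolidin-2-one | C/C=C/C(=O)N1[C@H](c2ccccc2)COC1=O
F5 | step 5 | (R)-3-[(3R,8E,12E)-3-methyl-13-phenyltrideca-8,12-dienoyl]-4-phenyloxazolidin-2-one | C[C@H](CCCC/C=C/CC/C=C/c1ccccc1)CC(=O)N1[C@H](c2ccccc2)COC1=O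
F6 | step 5 | (3R,8E,12E)-N-methoxy-N,3-dimethyl-13-phenyltrideca-8,12-dienamide | C[C@H](CCCC/C=C/CC/C=C/c1ccccc1)CC(=O)N(C)OC
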